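**Retrosynthetic overview**
1. Target 35 comes from acid 28 by lowering the C20 carboxyl to the C10 methyl group and by unmasking and oxidizing C15 (steps 17–21).
2. Acid 28 comes from the eight-membered lactone 25 by a ring-contracting Ireland–Claisen rearrangement: the temporary ring C10–C20(=O)–O–C17–C8–C7–C6–C5 shrinks to ring B (C5–C6–C7–C8–C9–C10) as C9–C10 forms and O–C17 breaks, so that C9, C10 and the C8=C17 methylene arise together.
3. Enabling feature: in ring B the exocyclic C17=C8 is allylic to C9, and C9 is bonded to the quaternary C10 that carries the one-carbon substituent C20; C17=C8–C9–C10–C20 is the pent-4-enoic acid array left by an ester-enolate Claisen, so C20 is carried as a carboxyl tied to C17 through oxygen (a bond absent from the target) and is reduced back to methyl afterwards.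
4. Lactone 25 comes from seco acid 24 by macrolactonization, and 24 from a B-alkyl Suzuki union of ring A diester 13 (C5 vinyl) with (E)-iodoallylic alcohol 21, which is made from (S)-citronellol and fixes C13 and the C8=C9 geometry.
5. Ring order: ring A first (step 6; C5 from an asymmetric vinyl addition, C4 from a lactone alkylation), the temporary lactone ring second (step 15), ring B last by contraction (step 16).

Key step: step 16

Assumption: the SMILES is read as the 18-methyl ester of (13S)-labd-8(17)-ene-15,18-dioic acid (4R,5R,9S,10R,13S; 4α-CO2Me, 4β-Me, 5α-H, 9α-H, 10β-Me); labdane numbering (C1–C20) is used for the atoms of all intermediates.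

**Route**

Step 1
Reactants: 1 5,6-dihydro-2H-pyran-2-one; 2 potassium vinyltrifluoroborate
Product: 3 (R)-4-vinyltetrahydro-2H-pyran-2-one
Conditions: [Rh(cod)2]BF4 (3 mol%), (R)-BINAP (3.3 mol%), toluene/H2O 10:1, 100 °C
Reagents that add atoms: none
Why: Rhodium-catalysed asymmetric conjugate addition (Hayashi–Miyaura type) of the vinyl group to the unsaturated lactone; the (R)-BINAP–rhodium vinyl species should select one enantioface of C3=C4 (ligand antipode chosen by analogy with the (S)-BINAP/cyclohexenone to (S)-product correlation), which sets the future C5.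

Step 2
Reactants: 3 (R)-4-vinyltetrahydro-2H-pyran-2-one; 4 1-chloro-3-iodopropane
Product: 6 (3S,4S)-3-(3-chloropropyl)-4-vinyltetrahydro-2H-pyran-2-one, via lithium enolate 5 (not isolated)
Conditions: LiN(i-Pr)2, THF, −78 °C; then 4, DMPU, −78 → −30 °C
Reagents that add atoms: none
Why: Kinetic lactone enolate alkylation in which the iodide reacts and the chloride is kept, the chain entering trans to the neighbouring vinyl group; this centre is re-enolized in step 3, so only its constitution matters.

Step 3
Reactants: 6 (3S,4S)-3-(3-chloropropyl)-4-vinyltetrahydro-2H-pyran-2-one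
Product: 8 (3R,4S)-3-(3-chloropropyl)-3-methyl-4-vinyltetrahydro-2H-pyran-2-one, via lithium enolate 7 (not isolated)
Conditions: LiN(i-Pr)2, THF, −78 °C; then MeI, DMPU, −78 → −20 °C
Reagents that add atoms: iodomethane, IC
Why: Second enolate alkylation that builds the quaternary centre (future C4): MeI should approach the enolate face anti to the pseudoaxial vinyl group, so methyl ends trans and the chloropropyl chain cis to vinyl, which is the 4β-methyl/4α-carboxyl arrangement relative to C5.

Step 4
Reactants: 8 (3R,4S)-3-(3-chloropropyl)-3-methyl-4-vinyltetrahydro-2H-pyran-2-one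
Product: 10 (2R,3S)-2-(3-chloropropyl)-2-methyl-3-vinylpentanedioic acid, via sodium hydroxy carboxylate 9 (not isolated)
Conditions: NaOH, THF/H2O, rt → 40 °C; then TEMPO (cat.), KBr (cat.), NaOCl, pH 10, 0 °C; then HCl (aq) to pH 2
Reagents that add atoms: sodium hydroxide, [Na+].[OH-]; water, O
Why: Saponification opens the lactone and the freed primary alcohol is oxidized in the same basic medium (TEMPO/hypochlorite oxidation) to the carboxylate before it can relactonize, which makes the C10 methylene α to a carboxyl; no stereocentre is touched.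

Step 5
Reactants: 10 (2R,3S)-2-(3-chloropropyl)-2-methyl-3-vinylpentanedioic acid
Product: 11 dimethyl (2R,3S)-2-(3-chloropropyl)-2-methyl-3-vinylpentanedioate
Conditions: Me3SiCHN2, toluene/MeOH 4:1, 0 °C → rt
Reagents that add atoms: trimethylsilyldiazomethane, C[Si](C)(C)C=[N+]=[N-]
Why: Diazoalkane esterification methylates both acids, the neopentyl one included, without forming a carboxylate that could displace the primary chloride.

Step 6
Reactants: 11 dimethyl (2R,3S)-2-(3-chloropropyl)-2-methyl-3-vinylpentanedioate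
Product: 13 dimethyl (1R,2R,3S)-1-methyl-2-vinylcyclohexane-1,3-dicarboxylate, via potassium enolate 12 (not isolated)
Conditions: KN(SiMe3)2, THF, −78 → 0 °C
Reagents that add atoms: none
Why: Intramolecular ester enolate alkylation (6-exo-tet): C10 is the only enolizable carbon and its enolate displaces the primary chloride to close ring A; the new C10 centre (expected trans to vinyl) is planarized again in step 16, so its configuration is irrelevant.

Step 7
Reactants: 14 (S)-citronellol
Product: 15 (S)-tert-butyl[(3,7-dimethyloct-6-en-1-yl)oxy]diphenylsilane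
Conditions: t-BuPh2SiCl, imidazole, CH2Cl2, rt
Reagents that add atoms: tert-butyl(chloro)diphenylsilane, CC(C)(C)[Si](Cl)(c1ccccc1)c1ccccc1
Why: Standard silylation of the primary alcohol; the silyl ether carries C15 at the alcohol level through all basic and reducing steps.

Step 8
Reactants: 15 (S)-tert-butyl[(3,7-dimethyloct-6-en-1-yl)oxy]diphenylsilane
Product: 16 (S)-6-[(tert-butyldiphenylsilyl)oxy]-4-methylhexanal
Conditions: OsO4 (2 mol%), NaIO4, 2,6-lutidine, dioxane/H2O 3:1, rt
Reagents that add atoms: sodium periodate, [Na+].[O-]I(=O)(=O)=O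
Why: Lemieux–Johnson oxidative cleavage of the trisubstituted alkene gives the aldehyde whose carbonyl carbon becomes C9; the remote stereocentre (future C13) is untouched.

Step 9
Reactants: 16 (S)-6-[(tert-butyldiphenylsilyl)oxy]-4-methylhexanal
Product: 17 (S)-tert-butyl[(7,7-dibromo-3-methylhept-6-en-1-yl)oxy]diphenylsilane
Conditions: CBr4, PPh3, CH2Cl2, 0 °C
Reagents that add atoms: carbon tetrabromide, BrC(Br)(Br)Br
Why: Corey–Fuchs dibromo-olefination (Wittig-type reaction of the dibromomethylene ylide) adds the carbon that becomes C8.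

Step 10
Reactants: 17 (S)-tert-butyl[(7,7-dibromo-3-methylhept-6-en-1-yl)oxy]diphenylsilane
Product: 19 (S)-8-[(tert-butyldiphenylsilyl)oxy]-6-methyloct-2-yn-1-ol, via lithium acetylide 18 (not isolated)
Conditions: n-BuLi (2.2 equiv), THF, −78 → 0 °C; then (CH2O)n, 0 °C → rt
Reagents that add atoms: formaldehyde (from paraformaldehyde), C=O
Why: Second stage of the Corey–Fuchs sequence (bromine–lithium exchange, rearrangement to the alkyne, deprotonation) followed by trapping of the acetylide with formaldehyde, which introduces C17 as the hydroxymethyl group.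

Step 11
Reactants: 19 (S)-8-[(tert-butyldiphenylsilyl)oxy]-6-methyloct-2-yn-1-ol
Product: 20 (S,E)-8-[(tert-butyldiphenylsilyl)oxy]-6-methyl-2-(tributylstannyl)oct-2-en-1-ol
Conditions: Pd(PPh3)2Cl2 (2 mol%), Bu3SnH (slow addition), THF, 0 °C → rt
Reagents that add atoms: tributyltin hydride, CCCC[SnH](CCCC)CCCC
Why: Palladium-catalysed syn hydrostannation of the propargylic alcohol should place tin mainly on the carbon next to the hydroxymethyl group and hydrogen cis to it, which fixes the alkene geometry (CH2OH cis to the chain); the minor distal regioisomer would be removed by chromatography.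

Step 12
Reactants: 20 (S,E)-8-[(tert-butyldiphenylsilyl)oxy]-6-methyl-2-(tributylstannyl)oct-2-en-1-ol
Product: 21 (S,E)-8-[(tert-butyldiphenylsilyl)oxy]-2-iodo-6-methyloct-2-en-1-ol
Conditions: I2, CH2Cl2, 0 °C
Reagents that add atoms: iodine, I-I
Why: Iododestannylation proceeds with retention of alkene geometry.

Step 13
Reactants: 13 dimethyl (1R,2R,3S)-1-methyl-2-vinylcyclohexane-1,3-dicarboxylate; 21 (S,E)-8-[(tert-butyldiphenylsilyl)oxy]-2-iodo-6-methyloct-2-en-1-ol
Product: 23 dimethyl (1R,2R,3S)-2-[(3Z,7S)-9-[(tert-butyldiphenylsilyl)oxy]-3-(hydroxymethyl)-7-methylnon-3-en-1-yl]-1-methylcyclohexane-1,3-dicarboxylate, via alkylborane 22 (not isolated)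
Conditions: 9-BBN, THF, 0 °C → rt; then 21, Pd(dppf)Cl2 (5 mol%), AsPh3, Cs2CO3, DMF/THF/H2O, rt
Reagents that add atoms: none
Why: B-alkyl Suzuki–Miyaura coupling: 9-BBN adds to the terminal carbon of the vinyl group and the alkylborane couples with the vinyl iodide with retention, which joins C7 to C8 and gives the (Z)-allylic alcohol (C17 cis to C11) needed for the C9 configuration.

Step 14
Reactants: 23 dimethyl (1R,2R,3S)-2-[(3Z,7S)-9-[(tert-butyldiphenylsilyl)oxy]-3-(hydroxymethyl)-7-methylnon-3-en-1-yl]-1-methylcyclohexane-1,3-dicarboxylate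
Product: 24 (1S,2R,3R)-2-[(3Z,7S)-9-[(tert-butyldiphenylsilyl)oxy]-3-(hydroxymethyl)-7-methylnon-3-en-1-yl]-3-(methoxycarbonyl)-3-methylcyclohexane-1-carboxylic acid
Conditions: LiOH, THF/MeOH/H2O, 40 °C; then HCl (aq) to pH 3
Reagents that add atoms: lithium hydroxide, [Li+].[OH-]
Why: Chemoselective saponification: the secondary C20 ester should be hydrolysed while the C18 ester on the quaternary C4 resists hydroxide (neopentyl-type hindrance); epimerization at C10 is without consequence.

Step 15
Reactants: 24 (1S,2R,3R)-2-[(3Z,7S)-9-[(tert-butyldiphenylsilyl)oxy]-3-(hydroxymethyl)-7-methylnon-3-en-1-yl]-3-(methoxycarbonyl)-3-methylcyclohexane-1-carboxylic acid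
Product: 25 methyl (1S,5Z,8R,9R)-5-[(4S)-6-[(tert-butyldiphenylsilyl)oxy]-4-methylhexylidene]-9-methyl-2-oxo-3-oxabicyclo[6.4.0]dodecane-9-carboxylate
Conditions: MNBA (2-methyl-6-nitrobenzoic anhydride), DMAP, Et3N, CH2Cl2, rt, slow addition of 24 (final 1 mM)
Reagents that add atoms: none
Why: Shiina macrolactonization (mixed anhydride, DMAP acyl transfer) under high dilution; the fused cyclohexane and the sp2 C8 restrict the seco acid enough that eight-membered closure should compete, as is known for substituted eight-membered lactones.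

Step 16
Reactants: 25 methyl (1S,5Z,8R,9R)-5-[(4S)-6-[(tert-butyldiphenylsilyl)oxy]-4-methylhexylidene]-9-methyl-2-oxo-3-oxabicyclo[6.4.0]dodecane-9-carboxylate
Product: 28 (13S)-15-[(tert-butyldiphenylsilyl)oxy]-18-methoxy-18-oxolabd-8(17)-en-20-oic acid, via silyl ketene acetal 26 (not isolated), via silyl ester 27 (not isolated)
Conditions: KN(SiMe3)2, Me3SiCl/Et3N (premixed), THF, −78 °C → rt; then toluene, 80 °C; then 1 M HCl, THF, 0 °C
Reagents that add atoms: none
Why: Proposed new method: deprotonation at C10 (the only enolizable position) and O-silylation give the ring-constrained ketene acetal 26 (C10=C20, with C5 and the ring oxygen necessarily cis), whose O–C17–C8=C9 allyl unit should undergo a concerted suprafacial [3,3]-sigmatropic (Ireland–Claisen) shift in which C10–C9 forms, O–C17 breaks and C8=C17 appears, so that the eight-membered ring (C10, C20, O, C17, C8, C7, C6, C5) contracts to ring B (C10, C9, C8, C7, C6, C5). The closest known reaction types are the ring-contracting ester-enolate Claisen rearrangement of macrocyclic lactones (four-atom contraction through an endocyclic alkene) and the enolate Claisen rearrangement of alkenyl dioxanones to dihydropyrans; the two-atom contraction through an exocyclic alkylidene proposed here has not been shown on this substrate class, but it gains a C=O bond, releases medium-ring strain and passes through an oxabicyclo[3.3.1]nonane-like chair–chair array that lacks the usual transannular H/H contact because the central bridge atom is oxygen. Ring B closes by C–C bond formation between the enolate carbon C10 and the alkene terminus C9 while the C5–C6–C7 tether spans positions 1 and 5 of the six-atom array (formally 6-endo-trig at C8=C9), and this short tether allows only the chair arrangement, the boat being geometrically out of reach. C9 is set by the (Z)-alkene geometry in that chair (C11, cis to C17, becomes equatorial and H9 axial, anti to C20), and C10 by the face on which the tether holds C9. The selectivity needed is trans ring fusion, which the existing C5 stereocentre should secure because the trans-decalin-like array keeps the quaternary C4 equatorial on the forming ring B, whereas the cis alternative forces C4 with its methyl and ester groups axial over ring B against H9 and C7. No other position can be enolized (the C18 ester sits on quaternary C4 and C15 is a silyl ether), and silylation at −78 °C suppresses ketene-forming loss of the allyloxide from the enolate.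

Step 17
Reactants: 28 (13S)-15-[(tert-butyldiphenylsilyl)oxy]-18-methoxy-18-oxolabd-8(17)-en-20-oic acid
Product: 30 methyl (13S)-15-[(tert-butyldiphenylsilyl)oxy]-20-oxolabd-8(17)-en-18-oate, via acid chloride 29 (not isolated)
Conditions: 1-chloro-N,N,2-trimethylprop-1-en-1-amine, CH2Cl2, 0 °C → rt; then LiAlH(Ot-Bu)3, THF, −78 °C
Reagents that add atoms: none
Why: The hindered acid is converted under neutral conditions into the acid chloride, which the bulky hydride should reduce only as far as the aldehyde at −78 °C; methyl ester, silyl ether and alkene are inert.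

Step 18
Reactants: 30 methyl (13S)-15-[(tert-butyldiphenylsilyl)oxy]-20-oxolabd-8(17)-en-18-oate
Product: 31 methyl (13S)-15-[(tert-butyldiphenylsilyl)oxy]-20-[(E)-2-(4-methylphenylsulfonyl)hydrazinylidene]labd-8(17)-en-18-oate
Conditions: TsNHNH2, EtOH, 60 °C
Reagents that add atoms: p-toluenesulfonyl hydrazide, Cc1ccc(cc1)S(=O)(=O)NN
Why: Condensation of the aldehyde with the sulfonyl hydrazide (hydrazone formation); no stereocentre is involved.

Step 19
Reactants: 31 methyl (13S)-15-[(tert-butyldiphenylsilyl)oxy]-20-[(E)-2-(4-methylphenylsulfonyl)hydrazinylidene]labd-8(17)-en-18-oate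
Product: 33 methyl (13S)-15-[(tert-butyldiphenylsilyl)oxy]labd-8(17)-en-18-oate, via N-boryl sulfonylhydrazine 32 (not isolated)
Conditions: catecholborane, CHCl3, 0 °C → rt; then NaOAc·3H2O, reflux
Reagents that add atoms: none
Why: Tosylhydrazone (Caglioti-type) reduction in its catecholborane variant: hydride adds to C=N, acetate-induced loss of sulfinate gives the alkyldiazene, and loss of N2 leaves C20 as the methyl group; cold catecholborane should not hydroborate the 1,1-disubstituted alkene.

Step 20
Reactants: 33 methyl (13S)-15-[(tert-butyldiphenylsilyl)oxy]labd-8(17)-en-18-oate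
Product: 34 methyl (13S)-15-hydroxylabd-8(17)-en-18-oate
Conditions: Bu4NF, THF, rt
Reagents that add atoms: none
Why: Fluoride-induced cleavage of the silyl ether; the hindered methyl ester and the alkene are unaffected.

Step 21
Reactants: 34 methyl (13S)-15-hydroxylabd-8(17)-en-18-oate
Product: 35 (13S)-18-methoxy-18-oxolabd-8(17)-en-15-oic acid (target)
Conditions: TEMPO (cat.), PhI(OAc)2, MeCN/H2O 1:1, rt
Reagents that add atoms: water, O
Why: TEMPO/PhI(OAc)2 oxidation of the primary alcohol through the aldehyde hydrate to the acid under near-neutral conditions that leave the exocyclic alkene and the hindered methyl ester untouched.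

**Compound list**
1 | 5,6-dihydro-2H-pyran-2-one | O=C1C=CCCO1 | starting material
2 | potassium vinyltrifluoroborate | C=C[B-](F)(F)F.[K+] | starting material
3 | (R)-4-vinyltetrahydro-2H-pyran-2-one | C=C[C@@H]1CCOC(=O)C1 | intermediate
4 | 1-chloro-3-iodopropane | ClCCCI | starting material
5 | lithium enolate of 3 (not isolated) | C=C[C@@H]1CCOC(O[Li])=C1 | intermediate
6 | (3S,4S)-3-(3-chloropropyl)-4-vinyltetrahydro-2H-pyran-2-one | C=C[C@@H]1CCOC(=O)[C@H]1CCCCl | intermediate
7 | lithium enolate of 6 (not isolated) | C=C[C@@H]1CCOC(O[Li])=C1CCCCl | intermediate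
8 | (3R,4S)-3-(3-chloropropyl)-3-methyl-4-vinyltetrahydro-2H-pyran-2-one | C=C[C@@H]1CCOC(=O)[C@]1(C)CCCCl | intermediate
9 | sodium (2R,3S)-2-(3-chloropropyl)-3-(2-hydroxyethyl)-2-methylpent-4-enoate (not isolated) | C=C[C@H](CCO)[C@@](C)(CCCCl)C(=O)[O-].[Na+] | intermediate
10 | (2R,3S)-2-(3-chloropropyl)-2-methyl-3-vinylpentanedioic acid | C=C[C@H](CC(=O)O)[C@@](C)(CCCCl)C(=O)O | intermediate
11 | dimethyl (2R,3S)-2-(3-chloropropyl)-2-methyl-3-vinylpentanedioate | C=C[C@H](CC(=O)OC)[C@@](C)(CCCCl)C(=O)OC | intermediate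
12 | potassium enolate of 11 at C10 (not isolated; enolate geometry not defined) | C=C[C@H](C=C(O[K])OC)[C@@](C)(CCCCl)C(=O)OC | intermediate
13 | dimethyl (1R,2R,3S)-1-methyl-2-vinylcyclohexane-1,3-dicarboxylate (ring A diester; the C3 epimer, labdane C10, serves equally) | COC(=O)[C@]1(C)CCC[C@H](C(=O)OC)[C@H]1C=C | intermediate
14 | (S)-citronellol | CC(C)=CCC[C@H](C)CCO | starting material
15 | (S)-tert-butyl[(3,7-dimethyloct-6-en-1-yl)oxy]diphenylsilane | CC(C)=CCC[C@H](C)CCO[Si](c1ccccc1)(c1ccccc1)C(C)(C)C | intermediate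
16 | (S)-6-[(tert-butyldiphenylsilyl)oxy]-4-methylhexanal | O=CCC[C@H](C)CCO[Si](c1ccccc1)(c1ccccc1)C(C)(C)C | intermediate
17 | (S)-tert-butyl[(7,7-dibromo-3-methylhept-6-en-1-yl)oxy]diphenylsilane | BrC(Br)=CCC[C@H](C)CCO[Si](c1ccccc1)(c1ccccc1)C(C)(C)C | intermediate
18 | lithium acetylide of (S)-tert-butyl[(3-methylhept-6-yn-1-yl)oxy]diphenylsilane (not isolated) | [Li]C#CCC[C@H](C)CCO[Si](c1ccccc1)(c1ccccc1)C(C)(C)C | intermediate
19 | (S)-8-[(tert-butyldiphenylsilyl)oxy]-6-methyloct-2-yn-1-ol | OCC#CCC[C@H](C)CCO[Si](c1ccccc1)(c1ccccc1)C(C)(C)C | intermediate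
20 | (S,E)-8-[(tert-butyldiphenylsilyl)oxy]-6-methyl-2-(tributylstannyl)oct-2-en-1-ol | OC/C(=C\CC[C@H](C)CCO[Si](c1ccccc1)(c1ccccc1)C(C)(C)C)[Sn](CCCC)(CCCC)CCCC | intermediate
21 | (S,E)-8-[(tert-butyldiphenylsilyl)oxy]-2-iodo-6-methyloct-2-en-1-ol | OC/C(I)=C\CC[C@H](C)CCO[Si](c1ccccc1)(c1ccccc1)C(C)(C)C | intermediate
22 | B-alkyl-9-BBN borane from 13 (boron on C7; not isolated) | COC(=O)[C@]1(C)CCC[C@H](C(=O)OC)[C@H]1CCB1C2CCCC1CCC2 | intermediate
23 | dimethyl (1R,2R,3S)-2-[(3Z,7S)-9-[(tert-butyldiphenylsilyl)oxy]-3-(hydroxymethyl)-7-methylnon-3-en-1-yl]-1-methylcyclohexane-1,3-dicarboxylate | COC(=O)[C@]1(C)CCC[C@H](C(=O)OC)[C@H]1CC/C(CO)=C/CC[C@H](C)CCO[Si](c1ccccc1)(c1ccccc1)C(C)(C)C | intermediate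
24 | (1S,2R,3R)-2-[(3Z,7S)-9-[(tert-butyldiphenylsilyl)oxy]-3-(hydroxymethyl)-7-methylnon-3-en-1-yl]-3-(methoxycarbonyl)-3-methylcyclohexane-1-carboxylic acid (seco acid) | COC(=O)[C@]1(C)CCC[C@H](C(=O)O)[C@H]1CC/C(CO)=C/CC[C@H](C)CCO[Si](c1ccccc1)(c1ccccc1)C(C)(C)C | intermediate
25 | methyl (1S,5Z,8R,9R)-5-[(4S)-6-[(tert-butyldiphenylsilyl)oxy]-4-methylhexylidene]-9-methyl-2-oxo-3-oxabicyclo[6.4.0]dodecane-9-carboxylate (eight-membered lactone C20(=O)–O–C17 fused to ring A; the C1 epimer, labdane C10, serves equally) | COC(=O)[C@]1(C)CCC[C@@H]2C(=O)OC/C(=C\CC[C@H](C)CCO[Si](c3ccccc3)(c3ccccc3)C(C)(C)C)CC[C@@H]12 | intermediate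
26 | trimethylsilyl ketene acetal of 25 (C10=C20, C5 cis to the ring oxygen; not isolated) | COC(=O)[C@]1(C)CCC/C2=C(\O[Si](C)(C)C)OC/C(=C\CC[C@H](C)CCO[Si](c3ccccc3)(c3ccccc3)C(C)(C)C)CC[C@@H]12 | intermediate
27 | trimethylsilyl ester of 28 (not isolated) | C=C1CC[C@@H]2[C@](C(=O)O[Si](C)(C)C)(CCC[C@@]2(C)C(=O)OC)[C@H]1CC[C@H](C)CCO[Si](c1ccccc1)(c1ccccc1)C(C)(C)C | intermediate
28 | (13S)-15-[(tert-butyldiphenylsilyl)oxy]-18-methoxy-18-oxolabd-8(17)-en-20-oic acid (4α-CO2Me, 5α-H, 9α-H, 10β-CO2H) | C=C1CC[C@@H]2[C@](C(=O)O)(CCC[C@@]2(C)C(=O)OC)[C@H]1CC[C@H](C)CCO[Si](c1ccccc1)(c1ccccc1)C(C)(C)C | intermediate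
29 | acid chloride of 28 at C20 (not isolated) | C=C1CC[C@@H]2[C@](C(=O)Cl)(CCC[C@@]2(C)C(=O)OC)[C@H]1CC[C@H](C)CCO[Si](c1ccccc1)(c1ccccc1)C(C)(C)C | intermediate
30 | methyl (13S)-15-[(tert-butyldiphenylsilyl)oxy]-20-oxolabd-8(17)-en-18-oate | C=C1CC[C@@H]2[C@](C=O)(CCC[C@@]2(C)C(=O)OC)[C@H]1CC[C@H](C)CCO[Si](c1ccccc1)(c1ccccc1)C(C)(C)C | intermediate
31 | (E)-p-toluenesulfonylhydrazone of 30 at C20 | C=C1CC[C@@H]2[C@](/C=N/NS(=O)(=O)c3ccc(C)cc3)(CCC[C@@]2(C)C(=O)OC)[C@H]1CC[C@H](C)CCO[Si](c1ccccc1)(c1ccccc1)C(C)(C)C | intermediate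
32 | N-(1,3,2-benzodioxaborol-2-yl)-N-(labdan-20-yl) sulfonylhydrazine from 31 (not isolated) | C=C1CC[C@@H]2[C@](CN(NS(=O)(=O)c3ccc(C)cc3)B3Oc4ccccc4O3)(CCC[C@@]2(C)C(=O)OC)[C@H]1CC[C@H](C)CCO[Si](c1ccccc1)(c1ccccc1)C(C)(C)C | intermediate
33 | methyl (13S)-15-[(tert-butyldiphenylsilyl)oxy]labd-8(17)-en-18-oate | C=C1CC[C@@H]2[C@](C)(CCC[C@@]2(C)C(=O)OC)[C@H]1CC[C@H](C)CCO[Si](c1ccccc1)(c1ccccc1)C(C)(C)C | intermediate
34 | methyl (13S)-15-hydroxylabd-8(17)-en-18-oate | C=C1CC[C@@H]2[C@](C)(CCC[C@@]2(C)C(=O)OC)[C@H]1CC[C@H](C)CCO | intermediate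
35 | (13S)-18-methoxy-18-oxolabd-8(17)-en-15-oic acid, CNP0135192.1 (4R,5R,9S,10R,13S) | C=C1CC[C@@H]2[C@](C)(CCC[C@@]2(C)C(=O)OC)[C@H]1CC[C@H](C)CC(=O)O | target

**Step count and risks**
Total step count: 21. Longest linear sequence: 15 steps (steps 1–6 then 13–21; the side-chain branch, steps 7–12 then 13–21, is equally long).

Steps most likely to fail:

1. Step 16 (the labelled step). The ketene acetal may fail to reach the bridged chair array before the enolate fragments by loss of the allyloxide, or it may rearrange with poor face selectivity at C10 and give cis ring fusion. The fallback uses known chemistry and gives up the lactone. It sets out from 13 and 21. Selective saponification of 13 (LiOH, as in step 14) should give (1S,2R,3R)-3-(methoxycarbonyl)-3-methyl-2-vinylcyclohexane-1-carboxylic acid F1. Carbodiimide esterification of F1 with 21 (EDC, DMAP, CH2Cl2) should give the iodoallyl ester F2. A conventional acyclic Ireland–Claisen rearrangement of F2 (KN(SiMe3)2, Me3SiCl, THF, −78 °C → rt, then aqueous acid) forms C9–C10 and should give the 2-iodoallyl acid F3; here the C9/C10 configuration rests on ketene acetal geometry and is less secure, so a diastereomer separation is expected. Hydroboration of the C5 vinyl group of F3 with excess 9-BBN, followed by intramolecular B-alkyl Suzuki coupling onto the vinyl iodide (Pd(dppf)Cl2, AsPh3, Cs2CO3, DMF/H2O), closes ring B directly as the six-membered ring and comes back to the route at 28.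

2. Step 15. Acyl transfer from the α-branched, hindered mixed anhydride to the alcohol may be slow, so that intermolecular esterification (diolide and oligomers) outruns eight-membered closure. The fallback reverses the polarity of the ring closure: a Mitsunobu lactonization of 24 (PPh3, DIAD, toluene, high dilution) activates the unhindered primary allylic carbon C17 instead of the hindered acyl carbon, and the carboxylate closes the ring by alkyl–oxygen bond formation. It sets out from 24 and comes back at 25 without any new compound.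

3. Step 19. Hydride delivery to the neopentyl, 1,3-diaxially shielded C=N may be too slow, so that the hydrazone survives or the diazene stage diverts. The fallback sets out from 30. NaBH4 reduction (MeOH, 0 °C) should give methyl (13S)-15-[(tert-butyldiphenylsilyl)oxy]-20-hydroxylabd-8(17)-en-18-oate F4. Xanthate formation (NaH, CS2, then MeI, THF) should give the O-(labdan-20-yl) S-methyl dithiocarbonate F5. Barton–McCombie deoxygenation of F5 (Bu3SnH, AIBN, toluene, 110 °C) comes back to the route at 33.

Further compounds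
F1 | step 16 | (1S,2R,3R)-3-(methoxycarbonyl)-3-methyl-2-vinylcyclohexane-1-carboxylic acid | COC(=O)[C@]1(C)CCC[C@H](C(=O)O)[C@H]1C=C
F2 | step 16 | 1-[(S,E)-8-[(tert-butyldiphenylsilyl)oxy]-2-iodo-6-methyloct-2-en-1-yl] 3-methyl (1S,2R,3R)-3-methyl-2-vinylcyclohexane-1,3-dicarboxylate | COC(=O)[C@]1(C)CCC[C@H](C(=O)OC/C(I)=C\CC[C@H](C)CCO[Si](c2ccccc2)(c2ccccc2)C(C)(C)C)[C@H]1C=C
F3 | step 16 | 1-[(6S)-8-[(tert-butyldiphenylsilyl)oxy]-2-iodo-6-methyloct-1-en-3-yl]-3-(methoxycarbonyl)-3-methyl-2-vinylcyclohexane-1-carboxylic acid, configured at C4, C5, C9 and C10 as in 28 | C=C(I)[C@H](CC[C@H](C)CCO[Si](c1ccccc1)(c1ccccc1)C(C)(C)C)[C@@]1(C(=O)O)CCC[C@@](C)(C(=O)OC)[C@@H]1C=C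
F0 | step 15 | none | none
F4 | step 19 | methyl (13S)-15-[(tert-butyldiphenylsilyl)oxy]-20-hydroxylabd-8(17)-en-18-oate | C=C1CC[C@@H]2[C@](CO)(CCC[C@@]2(C)C(=O)OC)[C@H]1CC[C@H](C)CCO[Si](c1ccccc1)(c1ccccc1)C(C)(C)C
F5 | step 19 | O-[(13S)-15-[(tert-butyldiphenylsilyl)oxy]-18-methoxy-18-oxolabd-8(17)-en-20-yl] S-methyl dithiocarbonate | C=C1CC[C@@H]2[C@](COC(=S)SC)(CCC[C@@]2(C)C(=O)OC)[C@H]1CC[C@H](C)CCO[Si](c1ccccc1)(c1ccccc1)C(C)(C)C
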